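The pyran ring C of the flavan unit is cut at C3–C4 and O1–C2. C4 is a diarylmethine ortho to the ring A oxygen O1: a hydroxyl placed on it leaves under acid, and both epimers give the same flat ortho-quinone methide (O1–C8a–C4a–C4). C3 and C2 map onto the methyl and carbonyl carbons of a 4'-oxygenated acetophenone, used as its enol silane. One chiral-phosphoric-acid-catalysed annulation forms C3–C4 and O1–C2, closes ring C and sets C4. Its precursor is (2-hydroxy-4,6-dimethoxyphenyl)(5,7-dibenzyloxyflavanon-8-yl)methanol, made from (S)-pinocembrin, whose centre is carried through; C2 is then brought to trans while O1 is the only free phenol.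

Key step: step 7

Locants: unprimed numbers and rings A and C belong to the flavan unit; the flavanone unit is numbered as a flavanone and its benzo ring is called ring D.

Assumption: natural (S)-pinocembrin is taken as enantiopure, and the route is written for the enantiomer of the phosphoric acid that serves the required methide face; a trial settles the choice.

Step 1
Reactants: 1 (S)-pinocembrin [(2S)-5,7-dihydroxyflavanone]
Product: 2 (2S)-5,7-bis(benzyloxy)flavanone
Conditions: BnBr (3 equiv), Ag2O (2 equiv), DMF, rt, dark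
Reagents that add atoms: benzyl bromide, BrCc1ccccc1
Why: Silver-oxide-mediated Williamson etherification should benzylate both phenols (the hydrogen-bonded 5-OH more slowly) in the absence of any base able to form the C3 enolate, so the retro-oxa-Michael ring opening that would racemise the flavanone C2 centre is avoided and no stereocentre is touched.

Step 2
Reactants: 2 (2S)-5,7-bis(benzyloxy)flavanone
Product: 3 (2S)-5,7-bis(benzyloxy)-8-iodoflavanone
Conditions: NIS (1.05 equiv), TFA (10 mol%), MeCN, 0 °C → rt
Reagents that add atoms: N-iodosuccinimide, O=C1CCC(=O)N1I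
Why: Electrophilic aromatic iodination of the trioxygenated ring D should go to C8, which is flanked by one benzyloxy group and the tied-back ring oxygen, and not to C6, which sits between two benzyloxy groups, the usual outcome for flavonoids whose 5-oxygen is alkylated; no stereocentre is formed.

Step 3
Reactants: 4 2-hydroxy-4,6-dimethoxybenzaldehyde
Product: 5 2-(tert-butyldimethylsilyloxy)-4,6-dimethoxybenzaldehyde
Conditions: TBSCl, imidazole, DMF, rt
Reagents that add atoms: tert-butyldimethylsilyl chloride, CC(C)(C)[Si](C)(C)Cl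
Why: Silyl ether formation removes the only acidic proton of the aldehyde, which would otherwise quench the aryl–chromium species of step 4, with a group that buffered fluoride can later take off without acid or base; no stereocentre is formed.

Step 4
Reactants: 3 (2S)-5,7-bis(benzyloxy)-8-iodoflavanone; 5 2-(tert-butyldimethylsilyloxy)-4,6-dimethoxybenzaldehyde
Product: 7 (2S)-5,7-bis(benzyloxy)-8-{[2-(tert-butyldimethylsilyloxy)-4,6-dimethoxyphenyl](hydroxy)methyl}flavanone (both carbinol epimers), via arylchromium dichloride 6 (not isolated)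
Conditions: CrCl2 (4 equiv), NiCl2 (2 mol%), 5 (1.5 equiv), DMF, rt; aqueous work-up
Reagents that add atoms: none
Why: Nozaki–Hiyama–Kishi coupling: zerovalent nickel inserts into the C8–I bond and hands the aryl group to chromium, and the resulting aryl–trivalent-chromium species 6 adds to the aldehyde only and is not basic, so the flavanone ketone and its C2 centre are left alone; the new carbinol centre forms without control, which does not matter because step 7 destroys it.

Step 5
Reactants: 7 (2S)-5,7-bis(benzyloxy)-8-{[2-(tert-butyldimethylsilyloxy)-4,6-dimethoxyphenyl](hydroxy)methyl}flavanone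
Product: 8 (2S)-5,7-bis(benzyloxy)-8-[hydroxy(2-hydroxy-4,6-dimethoxyphenyl)methyl]flavanone (both carbinol epimers)
Conditions: Bu4NF (1.2 equiv), AcOH (1.2 equiv), THF, 0 °C
Reagents that add atoms: none
Why: Fluoride-mediated desilylation buffered by acetic acid frees the ring A phenol under nearly neutral conditions, which should spare both the easily ionised diarylcarbinol and the base-sensitive flavanone centre; no stereocentre changes.

Step 6
Reactants: 9 4'-benzyloxyacetophenone
Product: 10 1-(4-benzyloxyphenyl)-1-(trimethylsilyloxy)ethene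
Conditions: TMSOTf, Et3N, CH2Cl2, 0 °C
Reagents that add atoms: trimethylsilyl trifluoromethanesulfonate, C[Si](C)(C)OS(=O)(=O)C(F)(F)F
Why: Soft enolisation of the methyl ketone (silyl triflate plus amine base) gives the only possible, terminal silyl enol ether; no stereocentre is formed.

Step 7
Reactants: 8 (2S)-5,7-bis(benzyloxy)-8-[hydroxy(2-hydroxy-4,6-dimethoxyphenyl)methyl]flavanone; 10 1-(4-benzyloxyphenyl)-1-(trimethylsilyloxy)ethene
Product: 13 (2S)-5,7-bis(benzyloxy)-8-[(4R)-2-(4-benzyloxyphenyl)-2-hydroxy-5,7-dimethoxychroman-4-yl]flavanone (hemiketal; anomer mixture; open hydroxy ketone tautomer in equilibrium), via ortho-quinone methide 11 (not isolated), via silyl ketal 12 (not isolated)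
Conditions: enantiopure 3,3'-bis(2,4,6-triisopropylphenyl)-1,1'-binaphthyl-2,2'-diyl hydrogen phosphate (10 mol%) of the sense that gives the (4R) product, 10 (2.5 equiv), powdered 4 Å molecular sieves, toluene, −20 °C → rt; then THF–H2O, AcOH, 0 °C
Reagents that add atoms: none
Why: The phosphoric acid dehydrates either epimer of 8 to the same planar ortho-quinone methide 11, held to the chiral phosphate by a hydrogen bond at the ring A oxygen; the enol silane carbon adds to the methide carbon (C3–C4, Mukaiyama–Michael addition) and the phenol oxygen then collapses onto the silyloxycarbenium carbon (O1–C2), a stepwise formal [4+2] that gives silyl ketal 12, hydrolysed to 13 on work-up. The closest known reaction type is the chiral-phosphoric-acid-catalysed enantioselective addition of enol-type nucleophiles to ortho-quinone methides generated in situ from ortho-hydroxybenzhydrols, which gives 4-aryl-2-chromanols. Ring C closes by 6-exo-trig attack of O1 on the carbonyl-derived carbon C2. C4 is set by the catalyst alone (reagent control over the remote flavanone centre; the carbinol configuration of 8 is lost in 11), whereas the anomeric C2 is left uncontrolled because step 8 removes it. The step needs face selectivity at the methide carbon and ring closure through O1 only: the first is served by the single hydrogen-bond anchor beside the methide and the ease of ionisation given by the oxygens ortho and para to it on both rings, the second by the benzyl ether on the flavanone O7, which leaves O1 as the only free oxygen ortho to the methide.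

Step 8
Reactants: 13 (2S)-5,7-bis(benzyloxy)-8-[(4R)-2-(4-benzyloxyphenyl)-2-hydroxy-5,7-dimethoxychroman-4-yl]flavanone
Product: 15 (2S)-5,7-bis(benzyloxy)-8-[(4R)-2-(4-benzyloxyphenyl)-5,7-dimethoxychroman-4-yl]flavanone (both C2 epimers), via oxocarbenium ion 14 (not isolated)
Conditions: Et3SiH (1.5 equiv), BF3·OEt2 (1.5 equiv), CH2Cl2, −78 °C; Et3N quench at −78 °C
Reagents that add atoms: none
Why: Ionic hydrogenation of a cyclic hemiketal: BF3 ionises 13 (the open hydroxy ketone cyclising first) to the aryl-stabilised oxocarbenium ion 14, which should take hydride from Et3SiH far faster than the trioxygenated flavanone ketone or the benzyl ethers react at −78 °C; C2 is created here without reliance on the face of hydride delivery, because step 9 equilibrates it.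

Step 9
Reactants: 15 (2S)-5,7-bis(benzyloxy)-8-[(4R)-2-(4-benzyloxyphenyl)-5,7-dimethoxychroman-4-yl]flavanone (both C2 epimers)
Product: 17 (2S)-5,7-bis(benzyloxy)-8-[(2S,4R)-2-(4-benzyloxyphenyl)-5,7-dimethoxychroman-4-yl]flavanone (flavan unit 2,4-trans), via ring-opened benzylic cation 16 (not isolated)
Conditions: BF3·OEt2 (0.2 equiv), CH2Cl2, −20 → 0 °C; Et3N quench
Reagents that add atoms: none
Why: Lewis-acid epimerisation of a 2-aryl cyclic benzylic ether by reversible SN1 ring opening: heterolysis of O1–C2 gives the 4-benzyloxybenzyl cation 16, and six-membered reclosure by O1 (the only free nucleophile, the flavanone oxygens being benzylated) should funnel both C2 epimers to the trans isomer, in which the C4 flavanonyl group is pseudo-axial, clear of the peri 5-methoxy group, and the C2 aryl group equatorial; C4 is not involved.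

Step 10
Reactants: 17 (2S)-5,7-bis(benzyloxy)-8-[(2S,4R)-2-(4-benzyloxyphenyl)-5,7-dimethoxychroman-4-yl]flavanone
Product: 18 (2S)-5,7-dihydroxy-8-[(2S,4R)-2-(4-hydroxyphenyl)-5,7-dimethoxychroman-4-yl]flavanone (target; flavan unit 2,4-trans)
Conditions: H2 (1 atm), 10% Pd/C, EtOAc–MeOH, rt
Reagents that add atoms: none
Why: Catalytic hydrogenolysis should cleave the three benzyl aryl ethers while the flavan O1–C2 bond and the hydrogen-bonded flavanone carbonyl, both known to survive these conditions in catechin- and naringenin-type compounds, stay intact; no stereocentre is affected.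

Compound list
1 | (S)-pinocembrin, (2S)-5,7-dihydroxyflavanone | Oc1cc(O)c2c(c1)O[C@H](c1ccccc1)CC2=O | starting material
2 | (2S)-5,7-bis(benzyloxy)flavanone | O=C1C[C@@H](c2ccccc2)Oc2cc(OCc3ccccc3)cc(OCc3ccccc3)c12 | intermediate
3 | (2S)-5,7-bis(benzyloxy)-8-iodoflavanone | Ic1c(OCc3ccccc3)cc(OCc3ccccc3)c2c1O[C@H](c1ccccc1)CC2=O | intermediate
4 | 2-hydroxy-4,6-dimethoxybenzaldehyde | COc1cc(O)c(C=O)c(OC)c1 | starting material
5 | 2-(tert-butyldimethylsilyloxy)-4,6-dimethoxybenzaldehyde | COc1cc(O[Si](C)(C)C(C)(C)C)c(C=O)c(OC)c1 | intermediate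
6 | [(2S)-5,7-bis(benzyloxy)-4-oxo-2-phenylchroman-8-yl]chromium dichloride (solvated, not isolated) | Cl[Cr](Cl)c1c(OCc3ccccc3)cc(OCc3ccccc3)c2c1O[C@H](c1ccccc1)CC2=O | intermediate
7 | (2S)-5,7-bis(benzyloxy)-8-{[2-(tert-butyldimethylsilyloxy)-4,6-dimethoxyphenyl](hydroxy)methyl}flavanone, both carbinol epimers | COc1cc(O[Si](C)(C)C(C)(C)C)c(c(OC)c1)C(O)c1c(OCc3ccccc3)cc(OCc3ccccc3)c2c1O[C@H](c1ccccc1)CC2=O | intermediate
8 | (2S)-5,7-bis(benzyloxy)-8-[hydroxy(2-hydroxy-4,6-dimethoxyphenyl)methyl]flavanone, both carbinol epimers | COc1cc(O)c(c(OC)c1)C(O)c1c(OCc3ccccc3)cc(OCc3ccccc3)c2c1O[C@H](c1ccccc1)CC2=O | intermediate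
9 | 4'-benzyloxyacetophenone | CC(=O)c1ccc(OCc2ccccc2)cc1 | starting material
10 | 1-(4-benzyloxyphenyl)-1-(trimethylsilyloxy)ethene | C=C(O[Si](C)(C)C)c1ccc(OCc2ccccc2)cc1 | intermediate
11 | 6-{[(2S)-5,7-bis(benzyloxy)-4-oxo-2-phenylchroman-8-yl]methylidene}-3,5-dimethoxycyclohexa-2,4-dien-1-one, ortho-quinone methide, methide geometry not fixed (not isolated) | COC1=CC(=O)C(=Cc2c(OCc3ccccc3)cc(OCc3ccccc3)c3c2O[C@H](c2ccccc2)CC3=O)C(OC)=C1 | intermediate
12 | (2S)-5,7-bis(benzyloxy)-8-[(4R)-2-(4-benzyloxyphenyl)-5,7-dimethoxy-2-(trimethylsilyloxy)chroman-4-yl]flavanone, silyl ketal, C2 uncontrolled (not isolated) | COc1cc(OC)c2c(c1)OC(O[Si](C)(C)C)(c1ccc(OCc3ccccc3)cc1)C[C@H]2c1c(OCc3ccccc3)cc(OCc3ccccc3)c2c1O[C@H](c1ccccc1)CC2=O | intermediate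
13 | (2S)-5,7-bis(benzyloxy)-8-[(4R)-2-(4-benzyloxyphenyl)-2-hydroxy-5,7-dimethoxychroman-4-yl]flavanone, hemiketal, anomer mixture | COc1cc(OC)c2c(c1)OC(O)(c1ccc(OCc3ccccc3)cc1)C[C@H]2c1c(OCc3ccccc3)cc(OCc3ccccc3)c2c1O[C@H](c1ccccc1)CC2=O | intermediate
14 | (4S)-2-(4-benzyloxyphenyl)-4-[(2S)-5,7-bis(benzyloxy)-4-oxo-2-phenylchroman-8-yl]-5,7-dimethoxy-4H-chromen-1-ium, oxocarbenium ion (not isolated) | COc1cc(OC)c2c(c1)[O+]=C(c1ccc(OCc3ccccc3)cc1)C[C@H]2c1c(OCc3ccccc3)cc(OCc3ccccc3)c2c1O[C@H](c1ccccc1)CC2=O | intermediate
15 | (2S)-5,7-bis(benzyloxy)-8-[(4R)-2-(4-benzyloxyphenyl)-5,7-dimethoxychroman-4-yl]flavanone, both C2 epimers (2,4-cis and 2,4-trans) | COc1cc(OC)c2c(c1)OC(c1ccc(OCc3ccccc3)cc1)C[C@H]2c1c(OCc3ccccc3)cc(OCc3ccccc3)c2c1O[C@H](c1ccccc1)CC2=O | intermediate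
16 | 4-benzyloxybenzyl cation formed by opening O1–C2 of 15, ring A phenol free (not isolated) | COc1cc(O)c(c(OC)c1)[C@@H](C[CH+]c1ccc(OCc3ccccc3)cc1)c1c(OCc3ccccc3)cc(OCc3ccccc3)c2c1O[C@H](c1ccccc1)CC2=O | intermediate
17 | (2S)-5,7-bis(benzyloxy)-8-[(2S,4R)-2-(4-benzyloxyphenyl)-5,7-dimethoxychroman-4-yl]flavanone, flavan unit 2,4-trans | COc1cc(OC)c2c(c1)O[C@H](c1ccc(OCc3ccccc3)cc1)C[C@H]2c1c(OCc3ccccc3)cc(OCc3ccccc3)c2c1O[C@H](c1ccccc1)CC2=O | intermediate
18 | (2S)-5,7-dihydroxy-8-[(2S,4R)-2-(4-hydroxyphenyl)-5,7-dimethoxychroman-4-yl]flavanone, flavan unit 2,4-trans | COc1cc(OC)c2c(c1)O[C@H](c1ccc(O)cc1)C[C@H]2c1c(O)cc(O)c2c1O[C@H](c1ccccc1)CC2=O | target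

Total step count: 10.
Longest linear sequence: 8 steps (steps 1, 2, 4, 5, 7, 8, 9 and 10, from 1).

Steps most likely to fail

1. Step 7. The enol silane may be lost to protodesilylation by the acid and by the water set free before it reaches the hindered methide. The methide face may also be poorly discriminated, because the nucleophile offers the phosphate no hydrogen bond and the catalyst has to override the flavanone centre. The fallback keeps the disconnection but changes the nucleophile class. It sets out from 8 and 9 and rejoins the route at 13. Ketone 9 is converted (NH2OH·HCl, NaOAc, EtOH) into (E)-4'-benzyloxyacetophenone oxime F1. Reductive acetylation (Fe powder, Ac2O, AcOH, toluene, 70 °C) turns this into the enamide N-[1-(4-benzyloxyphenyl)ethenyl]acetamide F2. Carbinol 8 and F2 under the same phosphoric acid, of the handedness required with this nucleophile, should give the 2-acetamidochroman F3, the amide N–H now binding the phosphoryl oxygen so that both partners are held by the catalyst. Mild aqueous acid (oxalic acid, THF–H2O) then hydrolyses the N,O-ketal to 13.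

2. Step 4. Addition of the doubly ortho-substituted aryl–chromium species to the hindered, electron-rich aldehyde may be slow, so that protodemetalation back to 2 or nickel-mediated biaryl formation takes over. The fallback sets out from 3 and rejoins the route at 7. Miyaura borylation (B2pin2, PdCl2(dppf), KOAc, dioxane, 80 °C) gives (2S)-5,7-bis(benzyloxy)-8-(4,4,5,5-tetramethyl-1,3,2-dioxaborolan-2-yl)flavanone F4. Base-free 1,2-addition of F4 to aldehyde 5, catalysed by [Rh(cod)OH]2 (dioxane–H2O, 60 °C), then gives 7.

3. Step 9. The C2 epimer equilibrium may stop short of the trans isomer. Repeated ionisation at C2 may also open slower leak channels: cleavage of a C4–aryl bond by adventitious protic acid, or fragmentation of the cation with loss of 4-benzyloxystyrene. The fallback sets out from 13, bypasses steps 8 and 9, and rejoins the route at 17. Corey–Bakshi–Shibata reduction of the open-chain aryl ketone form of 13 uses (S)-2-methyl-CBS-oxazaborolidine and BH3·SMe2 in THF at −20 °C. The trioxygenated, peri-flanked flavanone carbonyl should react much more slowly. This gives (2S)-5,7-bis(benzyloxy)-8-[(1R,3R)-3-(4-benzyloxyphenyl)-3-hydroxy-1-(2-hydroxy-4,6-dimethoxyphenyl)propyl]flavanone F5, with the carbinol centre set by the reagent. Mitsunobu cyclisation (PPh3, DIAD, THF, 0 °C) closes O1–C2 with inversion to give 17, the closure that also places the C2 aryl group equatorial.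

Further compounds
F1 | step 7 | (E)-4'-benzyloxyacetophenone oxime | O/N=C(C)/c1ccc(OCc2ccccc2)cc1
F2 | step 7 | N-[1-(4-benzyloxyphenyl)ethenyl]acetamide | C=C(NC(C)=O)c1ccc(OCc2ccccc2)cc1
F3 | step 7 | (2S)-8-[(4R)-2-acetamido-2-(4-benzyloxyphenyl)-5,7-dimethoxychroman-4-yl]-5,7-bis(benzyloxy)flavanone, C2 uncontrolled | COc1cc(OC)c2c(c1)OC(NC(C)=O)(c1ccc(OCc3ccccc3)cc1)C[C@H]2c1c(OCc3ccccc3)cc(OCc3ccccc3)c2c1O[C@H](c1ccccc1)CC2=O
F4 | step 4 | (2S)-5,7-bis(benzyloxy)-8-(4,4,5,5-tetramethyl-1,3,2-dioxaborolan-2-yl)flavanone | CC1(C)OB(OC1(C)C)c1c(OCc3ccccc3)cc(OCc3ccccc3)c2c1O[C@H](c1ccccc1)CC2=O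
F5 | step 9 | (2S)-5,7-bis(benzyloxy)-8-[(1R,3R)-3-(4-benzyloxyphenyl)-3-hydroxy-1-(2-hydroxy-4,6-dimethoxyphenyl)propyl]flavanone | COc1cc(O)c(c(OC)c1)[C@@H](C[C@@H](O)c1ccc(OCc3ccccc3)cc1)c1c(OCc3ccccc3)cc(OCc3ccccc3)c2c1O[C@H](c1ccccc1)CC2=O
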